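A percent in these tables is a share of the starting material charged, so what is left and what is made can be set against each other directly.

| setting | grey | green | maple | larch |
|---|---|---|---|---|
| starting material | 0.050 M | 0.050 M | 0.050 M | 0.050 M |
| partner | 0.10 M | 0.10 M | 0.100 M | 0.300 M |
| free catalyst | 1.2 mM | 0.40 mM | 0.80 mM | 0.80 mM |
| remark | run made earlier | run made earlier |  |  |
| time |  |  | 6.0 h | 6.0 h |

| run | time / h | catalyst intermediate A / % | catalyst intermediate C / % | target / % | starting material / % | catalyst intermediate D / % |
|---|---|---|---|---|---|---|
| grey | 0.417 | 5 | 1 | 3 | 69 | 0 |
| grey | 1.33 | 0 | 0 | 10 | 43 | 0 |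
| grey | 2.50 | 4 | 0 | 24 | 28 | 1 |
| grey | 4.00 | 0 | 1 | 36 | 13 | 3 |
| green | 0.250 | 2 | 0 | 0 | 86 | 0 |
| green | 0.667 | 5 | 0 | 2 | 69 | 0 |
| green | 1.50 | 1 | 0 | 3 | 43 | 2 |
| green | 4.00 | 0 | 0 | 10 | 22 | 5 |

(scatter of a reading: 2 percentage points)

* which of these there is most of at the end, counted by the starting material in it, maple (starting material / catalyst intermediate D / catalyst intermediate A / target / catalyst intermediate C)
* which of these there is most of at the end, counted by the starting material in it, larch (starting material / catalyst intermediate D / catalyst intermediate A / target / catalyst intermediate C)
* amount of the one of these that there is most of at the end, in percent of the starting material charged, maple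
* amount of the one of these that there is most of at the end, in percent of the starting material charged, larch

- a reading or a percentage of target counts all its forms, free or not

*What do you take from the grey run?* Its last reading: 13% of the starting material is left, so 87.0% is gone, and 36% is target. Target over starting material gone I call the catch (selectivity, in the usual term); here it is 0.414.

*And the green run?* At 4.00 h it has 22% left and 10% target, so its catch is 0.128, lower than grey's.

*Is that the catalyst?* Divided by the catalyst charged, they give 0.345 mM⁻¹ and 0.321 mM⁻¹, which lie close, and a reading of 10% carries 2 percentage points. Their mean is 0.333 mM⁻¹: the catch per millimolar, target per starting material gone, divided by the catalyst charged.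

*Where is that weak?* It is a reading at 4.00 h, and grey's catch was 0.333 at 2.50 h, so it may still rise.

*What do you commit to for maple?* From the fraction left, ln(charged over left) divided by time gives 0.510 h⁻¹ in grey and 0.379 h⁻¹ in green. Their mean, carried over to maple, gives my estimate of 6.95% left at 6.0 h. I take maple's catch as 0.266, so I reckon 24.8% target, if anything low. The catalyst charged in maple is 1.60% of the starting material charged, less than that estimated target.

*And larch?* Both runs stand at 0.10 M of partner, so I give no number.

The forecast says target for maple, 40% (32% to 48%), and target for larch, 60% (40% to 85%), holding that the starting material goes to a pool “which the catalyst then turns into target”. My maple number lies below its low end.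

Maple gives target, 30.0%, and larch target, 43.6%.

    catalyst intermediate C ⇌ released group + catalyst intermediate D (K = 0.0320 M, k = 0.210 s⁻¹)
    crystals ⇌ target, rate k2*(cs2 - [target]) while solid is left; crystals form when [target] > cs2 (solubility = 40.0 mM, k = 0.00340 s⁻¹)
    partner + catalyst intermediate A ⇌ catalyst intermediate B (K = 6.00 M⁻¹, k = 0.0450 M⁻¹ s⁻¹)
    catalyst intermediate B → catalyst intermediate C (k = 0.00400 s⁻¹)
    catalyst intermediate D ⇌ free catalyst + target (K = 0.0440 M, k = 0.0310 s⁻¹)
    starting material + free catalyst → catalyst intermediate A (k = 0.870 M⁻¹ s⁻¹)
    2 starting material → self-condensation product (k = 0.00200 M⁻¹ s⁻¹)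

Maple holds 62.9% as self-condensation product at 6.00 h, counted by the starting material in it. Its catch per millimolar at that time is 0.399 mM⁻¹, against the 0.333 mM⁻¹ I read off the earlier runs at 4.00 h, and larch, with 0.300 M of partner, reaches 0.552 mM⁻¹ at 6.00 h. The neighbour flask, maple with 0.060 M of partner, leaves 9.57% and makes 21.6% target, a catch per millimolar of 0.299 mM⁻¹.

Readings and results were computed from invented constants, noise included.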